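The earlier runs and the new flask are calculated with constants of no real substance, and the scatter is random.

You cannot tell from cedar and elm which charge makes the product: elm holds 1.47 times cedar's starting material and 1.46 times its partner. The flask pulls these apart, with cedar's starting material and elm's partner, so you must turn each setting by hand.

| flask | starting material | partner | precatalyst | remark | time |
|---|---|---|---|---|---|
| cedar | 1.7 M (in portions, 2) | 1.4 M | 2 mM | run made earlier; portions every 12 min |  |
| elm | 2.5 M (in portions, 2) | 2.04 M | 2 mM | run made earlier; portions every 12 min |  |
| flask | 1.7 M (in portions, 2) | 2.04 M | 2.0 mM | the portions of starting material follow each other after 12 min, the first at the start | 1.0 h |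

- cedar (time / min: product / %, starting material / %): 15.0: 3.3, 97.3; 30.0: 9.7, 89.9; 50.0: 21.3, 79.0; 60.0: 24.2, 74.5
- elm (time / min: product / %, starting material / %): 5.00: 0.5, 49.4; 12.0: 2.4, 46.5; 25.0: 7.6, 91.6; 60.0: 26.8, 74.4

(readings scatter by 1 percentage point)

- how much product the flask holds at 1.0 h, in percent of the starting material charged
- how much starting material the flask holds at 1.0 h, in percent of the starting material charged
- concentration of partner at 1.0 h, in M

Turn starting material first. If product simply scaled with it, the percentage would hold steady, as it nearly does from cedar's 24.2% to elm's 26.8%, and the flask would stand near those figures.

Turn partner next. Divide the molar product at 60.0 min by the molar partner charged: cedar gives 0.294, elm 0.328, and their mean is 0.311. This is the partner yield, the figure to watch. Carried to the flask, at the same time and the same precatalyst charge, it gives 37.3% product.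

Precatalyst gives these runs no handle: cedar, elm and the flask each hold 2.0 mM.

I side with partner, and that is a judgement, not a reading: the proposed steps use it twice, to start the catalyst and in the round, and starting material once. My reckoning is therefore 37.3% product, 62.7% starting material and 1.41 M partner.

The forecast, granting that “the runs cannot separate partner from starting material”, gives 33%, 67% and 1.48 M, with less product than my reckoning. The flask gives 36.3%, 63.6% and 1.42 M.

    starting material + free catalyst ⇌ catalyst intermediate A (K = 39.0 /M, k = 20.0 /M/min)
    partner + catalyst intermediate A ⇌ catalyst intermediate B (K = 0.160 /M, k = 18.0 /M/min)
    catalyst intermediate C → free catalyst + product (k = 33.0 /min)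
    partner + precatalyst → free catalyst + spent reagent (k = 0.0340 /M/min)
    free catalyst → spent catalyst (k = 0.00120 /min)
    catalyst intermediate B → catalyst intermediate C (k = 110 /min)

The flask's partner yield comes to 0.302, close to the carried 0.311. For a neighbour flask charged with 0.51 M of partner, 0.311 reckons 9.33% product; that neighbour stores 7.75%, a partner yield of 0.258. The flask has not come to rest at 1.0 h: 63.6% of its starting material still stands. Left until 10.0 h, the flask holds 0% starting material, the limiting reagent, and >99.9% product, so its partner yield climbs to 0.833 and 0.338 M of partner remains.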